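At early times a batch is a count of half-lives. The dawn run, with 17% product at 80.0 min, gives 298 min as its early half-life, the first-order half-life of substrate reckoned from a product reading at low conversion. The decision for the next batch is how hot to run it, with the charges held and the time fixed at 40 min.

common to all: free catalyst 75 µM

|  | substrate | reagent | temperature | remark | time |
|---|---|---|---|---|---|
| dawn | 0.050 M | 0.077 M | 30 °C | run made earlier |  |
| spring | 0.050 M | 0.12 M | 72 °C | run made earlier |  |
| dusk | 0.025 M | 0.055 M | 30 °C | run made earlier |  |
| zeta | 0.050 M | 0.0550 M | 60 °C |  | 40 min |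
| theta | 0.050 M | 0.0550 M | 35 °C |  | 40 min |
| eta | 0.050 M | 0.0550 M | 110 °C |  | 40 min |
| gamma | 0.050 M | 0.0550 M | 85 °C |  | 40 min |

| run | time / min | product / % | substrate / % |
|---|---|---|---|
| dawn | 20.0 | 3 | 94 |
| dawn | 40.0 | 8 | 93 |
| dawn | 80.0 | 17 | 82 |
| dawn | 240 | 44 | 55 |
| spring | 6.00 | 11 | 88 |
| spring | 15.0 | 22 | 76 |
| spring | 20.0 | 26 | 71 |
| spring | 30.0 | 33 | 66 |
| dusk | 25.0 | 5 | 91 |
| dusk | 60.0 | 22 | 84 |
| dusk | 120 | 30 | 70 |
| dusk | 240 | 52 | 52 |

(standard deviation of a reading: 2 percentage points)

- the flask with the highest amount of product, in percent of the substrate charged ("all alike" if they lie within 1.5 percentage points) (zeta / theta / eta / gamma / all alike)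
- final product, as a percentage of the substrate charged, in zeta
- final product, as a percentage of the substrate charged, in theta
- final product, as a percentage of the substrate charged, in eta
- final product, as a percentage of the substrate charged, in gamma

- the analysis behind the earlier runs scatters by 2 percentage points, standard deviation
- candidate steps: substrate + catalyst intermediate B -> catalyst intermediate C; reagent + free catalyst <-> catalyst intermediate A; catalyst intermediate A <-> released group + catalyst intermediate B; catalyst intermediate C <-> free catalyst + product

The count is the batch time over the early half-life, and the product fraction is one minus two to the minus count. The dawn run's last reading, 44% at 240 min, reckons to 287 min, so at 30 °C the half-life holds within the scatter. The spring run does not behave so well: its reading at 6.00 min gives 35.7 min, but its reading at 30.0 min gives 51.9 min. The scatter of 2 percentage points on the early reading covers part of that stretch, but not all of it. So I count only the cold flask. Theta gets 0.134 half-lives, which is 8.90% product, though the dawn run was colder and carried more reagent. I do not count forward at 72 °C or above, and I read zeta and gamma before I pay for the heat of eta.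

The forecast names eta, with 25% in zeta, 10% in theta, 50% in eta and 38% in gamma, on the ground that “more heat should still give more product, but with diminishing returns”. For theta it stands above my count.

The flasks give 29.6% in zeta, 11.1% in theta, 13.2% in eta and 22.6% in gamma, so zeta holds the most, and eta falls 37 points short of the forecast.

    substrate + catalyst intermediate B → catalyst intermediate C (k = 8.40 M⁻¹ s⁻¹, Ea = 60.0 kJ mol⁻¹)
    reagent + free catalyst ⇌ catalyst intermediate A (K = 21.0 M⁻¹, k = 33.0 M⁻¹ s⁻¹, Ea = 48.0 kJ mol⁻¹, ΔH = −26.0 kJ mol⁻¹)
    catalyst intermediate A ⇌ released group + catalyst intermediate B (K = 0.0170 M, k = 0.750 s⁻¹, Ea = 68.0 kJ mol⁻¹, ΔH = −69.0 kJ mol⁻¹)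
    catalyst intermediate C ⇌ free catalyst + product (K = 0.00930 M, k = 16.0 s⁻¹, Ea = 66.0 kJ mol⁻¹, ΔH = −61.0 kJ mol⁻¹)
    (constants at 60 °C)

In theta, the half-life of substrate by capture on catalyst intermediate B is 3.9 h at 19.2 min, longer than the batch of 40 min, and at 40.0 min the catalyst stands at 45.2% as catalyst intermediate B and 30.4% as catalyst intermediate A. That capture half-life is shorter than my 298 min, and theta ends at 1.25 times my count. The neighbour, theta read at 15 min, counts 0.0503 half-lives, which is 3.43% product, and 4.30% with that factor; the computed flask gives 4.32%.

The data were computed for substances that don't exist.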